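**Retrosynthetic overview**
- Last step: O-demethylation of the ring-B monomethyl ether of the target.
- Key disconnection: the diaryl ether C–O bond, made by a new Rh(II) carbene O–H insertion of 3,6-dibromo-2-methoxyphenol (ring B, O-nucleophile) into 3,5-dibromo-ortho-quinone diazide (ring A). The same step unveils the ring-A OH.
- Ring A piece: diazotisation of 2-amino-4,6-dibromophenol, which already carries both bromines in the right places.
- Ring B piece: mono-demethylation of 3,6-dibromoveratrole, made by double ortho-lithiation/bromination of veratrole.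
- No ring is constructed; both benzene rings are bought and joined once, convergently.

Assumption: the target has no stereocentre and no configurationally stable axis, so it is achiral and "single enantiomer" does not apply; the SMILES carry no stereo-descriptors.

**Step 1**
Reactants: 1 veratrole (1,2-dimethoxybenzene)
Product: 3 1,4-dibromo-2,3-dimethoxybenzene, via 3,6-dilithioveratrole 2 (not isolated)
Conditions: n-BuLi (3 equiv), TMEDA (3 equiv), hexane, 0 °C → rt, 24 h; then BrCl2C–CCl2Br (3.3 equiv), THF, −78 °C → rt
Reagents that add atoms: 1,2-dibromo-1,1,2,2-tetrachloroethane, BrC(Cl)(Cl)C(Cl)(Cl)Br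
Why: Double directed ortho-metalation: each OMe guides TMEDA-activated n-BuLi to the only two ortho C–H bonds (C3 and C6), and dilithio arene 2 takes Br+ from the polyhaloethane, giving the "both Br ortho to O" pattern that electrophilic bromination of a catechol ether cannot give.

**Step 2**
Reactants: 3 1,4-dibromo-2,3-dimethoxybenzene
Product: 5 3,6-dibromo-2-methoxyphenol, via sodium aryloxide 4 (not isolated)
Conditions: NaSEt (2 equiv), DMF, 100 °C, 3 h; then 1 M HCl
Reagents that add atoms: none
Why: Nucleophilic (SN2) O-demethylation by thiolate: the two OMe groups are equivalent, and once aryloxide 4 has formed the ring is too electron-rich for the second methyl ether to be cleaved, so the reaction stops at the mono-phenol.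

**Step 3**
Reactants: 6 2-amino-4,6-dibromophenol
Product: 8 2,4-dibromo-6-diazocyclohexa-2,4-dien-1-one, via arenediazonium chloride 7 (not isolated)
Conditions: NaNO2 (1.05 equiv), aq. HCl/AcOH, 0 °C; then NaOAc to pH 5, 0 °C, dark; filter, dry cold in vacuo (small batches, blast shield)
Reagents that add atoms: sodium nitrite, [Na+].[O-]N=O
Why: Diazotisation of an ortho-aminophenol: the 2-hydroxyarenediazonium ion 7 loses its acidic phenolic proton on buffering and the neutral ortho-quinone diazide 8 precipitates; both bromines are meta to N2+ and are not displaced.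

**Step 4**
Reactants: 5 3,6-dibromo-2-methoxyphenol (2.5 equiv); 8 2,4-dibromo-6-diazocyclohexa-2,4-dien-1-one (1 equiv)
Product: 10 2,4-dibromo-6-(3,6-dibromo-2-methoxyphenoxy)phenol, via oxonium ylide 9 (not isolated)
Conditions: Rh2(esp)2 (2 mol %), 4 Å MS, PhCF3/DCE, 70 °C, dark; 8 in DCE added by syringe pump over 4 h; excess 5 recovered by chromatography
Reagents that add atoms: none
Why: Proposed new method: Rh(II)-catalysed formal O–H insertion of a monocyclic, brominated ortho-quinone diazide into a di-ortho-substituted phenol to forge a hindered diaryl ether — Rh2(esp)2 extrudes N2 from 8 to give an electrophilic rhodium quinoid carbene at C6 (flanked only by C=O and C–H, so open to a hindered nucleophile), the phenolic oxygen of 5 adds to it to give oxonium ylide 9, and a 1,4-proton shift from O+ to the ring oxygen releases the catalyst and aromatises ring A, which is the driving force and places the new OH ortho to the new C–O bond with both bromines already in position; the closest known reaction type is Rh(II)-catalysed O–H insertion of diazonaphthoquinones and other diazo compounds into alcohols, water and carboxylic acids, and the new element is a benzo-quinone diazide reacting with a hindered, electron-poor phenol, with Wolff ring contraction and azo coupling held back by working in the dark, below 80 °C and without base, and C–Br bonds inert to Rh(II).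

**Step 5**
Reactants: 10 2,4-dibromo-6-(3,6-dibromo-2-methoxyphenoxy)phenol
Product: 12 3,6-dibromo-2-(3,5-dibromo-2-hydroxyphenoxy)phenol, via bis(dibromoboryl) ether 11 (not isolated)
Conditions: BBr3 (3 equiv), CH2Cl2, −78 °C → rt, 12 h; then ice-water
Reagents that add atoms: none
Why: Lewis-acid O-demethylation (BBr3 ether cleavage): boron binds the methoxy oxygen and bromide removes the methyl group by SN2, the diaryl ether and C–Br bonds are inert, and hydrolysis of the B–O bonds on work-up frees both phenols.

**Compound list**
1 | veratrole (1,2-dimethoxybenzene) | COc1ccccc1OC | starting material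
2 | 3,6-dilithioveratrole (1,4-dilithio-2,3-dimethoxybenzene) | [Li]c1ccc([Li])c(OC)c1OC | intermediate
3 | 1,4-dibromo-2,3-dimethoxybenzene | COc1c(Br)ccc(Br)c1OC | intermediate
4 | sodium 3,6-dibromo-2-methoxyphenoxide | COc1c(Br)ccc(Br)c1[O-].[Na+] | intermediate
5 | 3,6-dibromo-2-methoxyphenol | COc1c(Br)ccc(Br)c1O | intermediate
6 | 2-amino-4,6-dibromophenol | Nc1cc(Br)cc(Br)c1O | starting material
7 | 3,5-dibromo-2-hydroxybenzenediazonium chloride | Oc1c(Br)cc(Br)cc1[N+]#N.[Cl-] | intermediate
8 | 2,4-dibromo-6-diazocyclohexa-2,4-dien-1-one (3,5-dibromo-ortho-quinone diazide) | O=C1C(Br)=CC(Br)=CC1=[N+]=[N-] | intermediate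
9 | (3,5-dibromo-2-oxidophenyl)(3,6-dibromo-2-methoxyphenyl)oxonium, the oxonium ylide drawn without rhodium | COc1c(Br)ccc(Br)c1[OH+]c1cc(Br)cc(Br)c1[O-] | intermediate
10 | 2,4-dibromo-6-(3,6-dibromo-2-methoxyphenoxy)phenol | COc1c(Br)ccc(Br)c1Oc1cc(Br)cc(Br)c1O | intermediate
11 | dibromo{3,6-dibromo-2-[3,5-dibromo-2-(dibromoboryloxy)phenoxy]phenoxy}borane | BrB(Br)Oc1c(Br)cc(Br)cc1Oc1c(Br)ccc(Br)c1OB(Br)Br | intermediate
12 | 3,6-dibromo-2-(3,5-dibromo-2-hydroxyphenoxy)phenol (CNP0181200.0, achiral) | Oc1c(Br)cc(Br)cc1Oc1c(Br)ccc(Br)c1O | target

**Totals**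
Total step count: 5. Longest linear sequence: 4 (steps 1, 2, 4, 5); step 3 is the one-step side arm.

**Three steps most likely to fail**

Step 4 (the proposed new step). The risks are slow N2 loss from the electron-poor diazide, Wolff ring contraction, azo coupling, and arylation of the para C–H of 5 or of the product phenol. The fallback uses known chemistry only; it sets out from 5 and comes back at 10. SNAr of 5 on 2-fluorobenzaldehyde (O=Cc1ccccc1F; K2CO3, DMAc, 120 °C) gives 2-(3,6-dibromo-2-methoxyphenoxy)benzaldehyde F1. Baeyer–Villiger (Dakin-type) oxidation with mCPBA in CH2Cl2 gives 2-(3,6-dibromo-2-methoxyphenoxy)phenyl formate F2. Methanolysis (cat. K2CO3, MeOH, rt) gives 2-(3,6-dibromo-2-methoxyphenoxy)phenol F3. Br2 (2.05 equiv, AcOH/CH2Cl2, 0 °C) then brominates only the free-phenol ring, ortho and para to its OH, and gives 10; the ring-B dibromoanisole is too deactivated to react.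

Step 1. The risks are an incomplete second lithiation, mono-/dibromide mixtures and Li/Br scrambling during the quench. The fallback sets out from 1 and comes back at 3, using silicon as a placeholder installed one position at a time. Monolithiation (n-BuLi 1.1 equiv, TMEDA, Et2O, 0 °C → rt) and TMSCl give (2,3-dimethoxyphenyl)trimethylsilane F4. A second ortho-metalation at the one remaining ortho position, again quenched with TMSCl, gives (2,3-dimethoxy-1,4-phenylene)bis(trimethylsilane) F5; a C–Si bond, unlike a C–Br bond, survives n-BuLi. Ipso-bromodesilylation with Br2 (2.1 equiv, CH2Cl2, 0 °C) then gives 3.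

Step 2. The risk is thiolate attack on C–Br or reductive debromination at 100 °C. The fallback sets out from 3 and comes back at 5. Exhaustive demethylation with BBr3 (CH2Cl2, −78 °C → rt; water work-up) gives 3,6-dibromobenzene-1,2-diol F6. Mono-methylation of this symmetric diol with MeI (1.0 equiv) and K2CO3 (1.0 equiv) in acetone at rt gives 5; the only over-methylated by-product is 3 itself, which is recycled, and unreacted diol is recovered.

**Further compounds**
F1 | step 4 | 2-(3,6-dibromo-2-methoxyphenoxy)benzaldehyde | COc1c(Br)ccc(Br)c1Oc1ccccc1C=O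
F2 | step 4 | 2-(3,6-dibromo-2-methoxyphenoxy)phenyl formate | COc1c(Br)ccc(Br)c1Oc1ccccc1OC=O
F3 | step 4 | 2-(3,6-dibromo-2-methoxyphenoxy)phenol | COc1c(Br)ccc(Br)c1Oc1ccccc1O
F4 | step 1 | (2,3-dimethoxyphenyl)trimethylsilane | COc1cccc([Si](C)(C)C)c1OC
F5 | step 1 | (2,3-dimethoxy-1,4-phenylene)bis(trimethylsilane) | COc1c([Si](C)(C)C)ccc([Si](C)(C)C)c1OC
F6 | step 2 | 3,6-dibromobenzene-1,2-diol | Oc1c(Br)ccc(Br)c1O
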